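**Retrosynthetic overview**
- Structural feature: ring B (C5–C10) carries methyl groups on C8 and C10 on either side of the oxygenated C9. This is the substitution pattern of 2,6-dimethylphenol, with the phenol oxygen as the C9 oxygen. Ring B is therefore bought as the arene and dearomatized to the para-quinone monoketal, with C6 masked.
- Key disconnection at C1–C10 and C4–C5: the C10=C5 enone bond of the prochiral ketal dienone is the dienophile for a 3-siloxypenta-1,3-diene (C1–C4 plus one C4 methyl) under a chiral titanium Lewis acid. This closes ring A and makes the quaternary C10.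
- Adjustment after the cycloaddition: C4 is made quaternary by α′-methylation of the Δ1-3-enone. The C6 ketone is used to flatten C5 as a dienol triflate and is then removed. α-Face hydrogenation gives the trans-decalin, C8 is equilibrated and C3 is reduced.
- C9 and side chain: methylenation, α-epoxidation and opening at C11 by a furan-3-ylmethyl nucleophile (C12–C16) set the 9α-OH. The furan becomes the butenolide and the acetate is added last.
- Ring order: B (arene), then A ([4+2]), then the butenolide (brought in as a furan).

Key step: step 3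

**Remarks**
- Numbering: labdane numbering is used throughout. Ring A is C1–C5 and C10, ring B is C5–C10, the chain is C11–C12 and the butenolide is C13–C16. Bicyclic intermediates are named as decalins with this numbering. β is the face of the C10 methyl.
- Catalyst of step 3: the sense of induction on this dienone cannot be predicted with confidence, so the ligand antipode that delivers adduct 6 as drawn is the one to be used.
- C5 correction: the cis/trans equilibrium of a 4,4-dimethyl-6-ketone of this decalin is expected to be shallow, because the equatorial C4 methyl eclipses the C6 carbonyl in the trans isomer. C5 is therefore not corrected by equilibration. It is made trigonal through the C6 ketone, and the hydrogen is returned from the α face.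

**Step 1**
Reactants: 1 2,6-dimethylphenol
Product: 3 4,4-dimethoxy-2,6-dimethylcyclohexa-2,5-dien-1-one, via 4-methoxy-2,6-dimethylphenol 2 (not isolated)
Conditions: PhI(OAc)2 (2.2 equiv), MeOH, 0 °C → rt
Reagents that add atoms: methanol, CO
Why: Hypervalent-iodine oxidative dearomatization, in which methanol attacks the free para carbon of the aryloxy-iodane, the resulting 4-methoxyphenol is oxidized again in the same way, and the two ortho methyls block ortho attack; no stereocenter is formed.

**Step 2**
Reactants: 4 pent-1-en-3-one (ethyl vinyl ketone)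
Product: 5 (Z)-3-(tert-butyldimethylsilyloxy)penta-1,3-diene
Conditions: TBSOTf (1.1 equiv), Et3N (1.5 equiv), Et2O, 0 °C
Reagents that add atoms: tert-butyldimethylsilyl triflate, CC(C)(C)[Si](C)(C)OS(=O)(=O)C(F)(F)F
Why: Soft enolization and O-silylation of the ethyl ketone gives the 2-siloxydiene, and the (Z)-enol ether should prevail because the methyl turns away from the vinyl group when the silyloxocarbenium ion is deprotonated.

**Step 3**
Reactants: 3 4,4-dimethoxy-2,6-dimethylcyclohexa-2,5-dien-1-one; 5 (Z)-3-(tert-butyldimethylsilyloxy)penta-1,3-diene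
Product: 6 3-(tert-butyldimethylsilyloxy)-6,6-dimethoxy-4α,8,10β-trimethyl-5βH-decal-2,7-dien-9-one (cis-fused adduct)
Conditions: BINOL (22 mol %; the antipode that gives 6), TiCl2(OiPr)2 (20 mol %), 4 Å MS, CH2Cl2, −30 → 0 °C; 5 (2 equiv)
Reagents that add atoms: none
Why: The titanium(IV) binaphtholate binds the C9 carbonyl, the only free carbonyl because C6 is held as the ketal, and lowers the LUMO of the C10=C5 enone bond, which then undergoes a concerted but asynchronous normal-demand [4+2] cycloaddition in which C4–C5 bonding runs ahead of C1–C10. The closest known reaction type is the chiral titanium- or boron-Lewis-acid-catalysed Diels–Alder reaction of para-quinone monoketals and quinones with 2-siloxydienes. Ring A is closed as a six-membered carbocycle by intermolecular suprafacial–suprafacial cycloaddition, both ring bonds (C1–C10 and C4–C5) being made in this one step. C10 is fixed by the catalyst, which must select one of the two enantiotopic alkene/face pairs of the dienone; C5 follows from suprafacial addition (H5 cis to the C10 methyl); C4 follows from the endo transition state together with the (Z)-enol ether geometry, which places the methyl outside and hence trans to H5. Regioselectivity requires the enol-ether β-carbon (the CHCH3 terminus) to attack the enone β-carbon C5, which the single free carbonyl and the siloxy donor secure against the weaker opposing bias of the terminal methyl. Monoaddition is secured because the surviving C7=C8 enone is flanked by the new quaternary C10.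

**Step 4**
Reactants: 6 cis-fused adduct
Product: 7 6,6-dimethoxy-4α,8,10β-trimethyl-5βH-decal-1,7-diene-3,9-dione (cis-fused)
Conditions: Pd(OAc)2 (1.1 equiv), MeCN, rt → 40 °C
Reagents that add atoms: none
Why: Saegusa–Ito oxidation, in which Pd(II) replaces silicon at the C2=C3 enol ether and the only β-hydrogens sit on C1, so syn β-hydride elimination gives the Δ1-3-enone and leaves C4–H as the single enolizable position of the molecule.

**Step 5**
Reactants: 7 cis-fused dienedione ketal
Product: 9 6,6-dimethoxy-4,4,8,10β-tetramethyl-5βH-decal-1,7-diene-3,9-dione (cis-fused), via lithium C3–C4 dienolate 8 (not isolated)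
Conditions: LDA (1.2 equiv), THF, −78 °C; MeI (5 equiv), DMPU, −78 → 0 °C
Reagents that add atoms: iodomethane, CI
Why: Kinetic α′-deprotonation of the enone gives the cross-conjugated dienolate (C2 is vinylic, and C10 and the ketal carbon carry no hydrogen), and SN2 C-methylation makes C4 quaternary, which removes the C4 stereocenter.

**Step 6**
Reactants: 9 4,4-dimethyl ketal
Product: 10 4,4,8,10β-tetramethyl-5βH-decal-1,7-diene-3,6,9-trione (cis-fused enedione)
Conditions: 1 M aq HCl, THF, 0 °C → rt
Reagents that add atoms: water, O
Why: Acid-catalysed ketal hydrolysis through the methoxy-oxocarbenium ion unmasks the C6 ketone, and any partial epimerization at C5 is harmless because C5 becomes trigonal in the next step.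

**Step 7**
Reactants: 10 cis-fused enedione
Product: 12 4,4,8,10β-tetramethyl-3,9-dioxodecal-1,5,7-trien-6-yl triflate, via potassium C5–C6 dienolate 11 (not isolated)
Conditions: KHMDS (1.1 equiv), THF, −78 °C; N-(5-chloro-2-pyridyl)triflimide (1.2 equiv), −78 → −20 °C
Reagents that add atoms: N-(5-chloro-2-pyridyl)bis(trifluoromethanesulfonimide), FC(F)(F)S(=O)(=O)N(c1ccc(Cl)cn1)S(=O)(=O)C(F)(F)F
Why: Kinetic enolate formation and O-sulfonylation (enol triflate synthesis), in which C5–H is the only sp3 α-hydrogen of the three carbonyl groups, so its removal and trapping on oxygen give the C5=C6 dienol triflate and erase the cis ring-fusion stereocenter.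

**Step 8**
Reactants: 12 dienol triflate
Product: 13 4,4,8,10β-tetramethyldecal-1,5,7-triene-3,9-dione
Conditions: Pd(OAc)2 (5 mol %), PPh3 (10 mol %), HCO2H (2 equiv), Et3N (3 equiv), DMF, 60 °C
Reagents that add atoms: none
Why: Palladium-catalysed formate reduction of a vinyl triflate (oxidative addition, decarboxylation of formate to Pd–H, reductive elimination) replaces C6–O by C6–H without touching the ketones, which removes the C6 oxygen.

**Step 9**
Reactants: 13 trienedione
Product: 14 4,4,8,10β-tetramethyl-5αH-decalin-3,9-dione (trans-fused; C8 epimers)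
Conditions: H2 (60 bar), 10 % Pd/C, EtOAc, 50 °C
Reagents that add atoms: none
Why: Heterogeneous catalytic hydrogenation saturates the Δ1 and Δ7 enone bonds first and then, under pressure, the hindered Δ5 bond, which can reach the metal only with its α face because the β face carries the methyls on C10 and C4, so H5 is delivered α and the decalin becomes trans-fused, as in the classical reduction of 4,4,10-trimethyl-Δ5-octalins.

**Step 10**
Reactants: 14 trans-dione (C8 epimers)
Product: 15 4,4,8α,10β-tetramethyl-5αH,8βH-decalin-3,9-dione
Conditions: NaOMe (0.3 equiv), MeOH, rt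
Reagents that add atoms: none
Why: Base-mediated epimerization through the C8=C9 enolate places the C8 methyl in the equatorial α position, because the β epimer suffers a 1,3-diaxial methyl/methyl contact with the C10 methyl, while C5 and C10 have no adjacent carbonyl hydrogen path and cannot change.

**Step 11**
Reactants: 15 8α-methyl dione
Product: 16 3β-hydroxy-4,4,8α,10β-tetramethyl-5αH-decalin-9-one
Conditions: NaBH4 (0.5 equiv), MeOH–CH2Cl2, −40 °C
Reagents that add atoms: none
Why: Chemoselective borohydride reduction, in which C9 is shielded on both sides (quaternary C10, methyl-bearing C8) while C3 has a methylene neighbour, and hydride attacks C3 axially from the α face, away from the axial 4β and 10β methyls, to give the equatorial 3β-alcohol.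

**Step 12**
Reactants: 16 hydroxy ketone
Product: 17 9-methylene-4,4,8α,10β-tetramethyl-5αH-decalin-3β-ol (drim-9(11)-en-3β-ol)
Conditions: Ph3PCH3Br (6 equiv), KOtBu (5.5 equiv), toluene, 100 °C
Reagents that add atoms: methyltriphenylphosphonium bromide, C[P+](c1ccccc1)(c1ccccc1)c1ccccc1.[Br-]
Why: Wittig methylenation with excess non-stabilized ylide at high temperature is the standard treatment of hindered ketones; one equivalent only deprotonates the 3-OH, and reversible enolization keeps C8 in its equatorial configuration.

**Step 13**
Reactants: 17 exocyclic alkene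
Product: 18 9α,11-epoxydriman-3β-ol (spiro-epoxide; oxygen axial α and C11 equatorial β)
Conditions: mCPBA (1.2 equiv), CH2Cl2, 0 °C
Reagents that add atoms: 3-chloroperoxybenzoic acid, OOC(=O)c1cccc(Cl)c1
Why: Prilezhaev epoxidation, in which the peracid reaches the C9=C11 bond from the α face, anti to the axial C10 methyl next to the alkene, so the oxygen ends up 9α and C11 β, which sets C9.

**Step 14**
Reactants: 19 furan-3-ylmethanol
Product: 20 3-(chloromethyl)furan
Conditions: SOCl2, pyridine, Et2O, 0 °C
Reagents that add atoms: thionyl chloride, ClS(Cl)=O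
Why: Chlorodehydroxylation through the chlorosulfite, with pyridine scavenging HCl so that the acid-sensitive furan is spared; no stereocenter is involved.

**Step 15**
Reactants: 18 9α,11-epoxydriman-3β-ol; 20 3-(chloromethyl)furan
Product: 22 15,16-epoxylabda-13(16),14-diene-3β,9α-diol, via furan-3-ylmethylmagnesium chloride 21 (not isolated)
Conditions: 20 (4 equiv), Mg, THF, 0 °C → rt; then CuI (15 mol %), 18, THF, −30 °C → rt
Reagents that add atoms: none
Why: Copper-catalysed Grignard opening of a 2,2-disubstituted epoxide by SN2 attack at the primary carbon C11 forms C11–C12, and because the C9–O bond is not broken the 9α configuration is kept; one equivalent of reagent is consumed by the free 3-OH.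

**Step 16**
Reactants: 22 furan diol
Product: 24 3β,9α,16-trihydroxylabd-13-en-15,16-olide (γ-hydroxybutenolide; C16 epimers), via furan endoperoxide 23 (not isolated)
Conditions: O2, visible light, rose bengal (cat.), iPr2NEt, CH2Cl2, −78 °C → rt
Reagents that add atoms: dioxygen, O=O
Why: [4+2] cycloaddition of singlet oxygen to the furan followed by amine-induced Kornblum–DeLaMare fragmentation, in which the hindered base removes the less shielded bridgehead hydrogen (on C15, remote from the chain), so C15 becomes the carbonyl and C16 the hemiacetal carbon.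

**Step 17**
Reactants: 24 γ-hydroxybutenolide
Product: 26 3β,9α-dihydroxylabd-13-en-15,16-olide, via sodium (Z)-hydroxy-enoate 25 (not isolated)
Conditions: NaBH4, EtOH, 0 °C; then 1 M HCl to pH 3
Reagents that add atoms: none
Why: Borohydride reduces the aldehyde of the ring-opened formyl-carboxylate tautomer, and acidification lactonizes the (Z)-4-hydroxy-enoate to the β-substituted butenolide, which removes the hemiacetal stereocenter.

**Step 18**
Reactants: 26 diol butenolide
Product: 27 3β-acetoxy-9α-hydroxylabd-13-en-15,16-olide (CNP0578261.2)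
Conditions: Ac2O, pyridine, DMAP (cat.), CH2Cl2, 0 °C → rt
Reagents that add atoms: acetic anhydride, CC(=O)OC(C)=O
Why: DMAP-catalysed acylation occurs only at the secondary equatorial 3β-OH, with retention at C3, because the tertiary axial 9α-OH between C8 and the quaternary C10 is too hindered to react.

**Compound list**
1 | 2,6-dimethylphenol | Cc1cccc(C)c1O | starting material
2 | 4-methoxy-2,6-dimethylphenol | COc1cc(C)c(O)c(C)c1 | intermediate
3 | 4,4-dimethoxy-2,6-dimethylcyclohexa-2,5-dien-1-one | COC1(OC)C=C(C)C(=O)C(C)=C1 | intermediate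
4 | pent-1-en-3-one | CCC(=O)C=C | starting material
5 | (Z)-3-(tert-butyldimethylsilyloxy)penta-1,3-diene | C/C=C(/C=C)O[Si](C)(C)C(C)(C)C | intermediate
6 | cis-fused adduct (C3 silyl enol ether, C6 ketal, 4α-Me, 5β-H, 10β-Me) | CC(C)(C)[Si](C)(C)OC1=CC[C@@]2(C)[C@H](C(OC)(OC)C=C(C)C2=O)[C@@H]1C | intermediate
7 | cis-fused Δ1,Δ7-diene-3,9-dione 6-ketal (4α-Me) | O=C1C=C[C@@]2(C)[C@H](C(OC)(OC)C=C(C)C2=O)[C@@H]1C | intermediate
8 | lithium C3–C4 dienolate of 7 | [Li+].[O-]C=1C=C[C@@]2(C)[C@H](C(OC)(OC)C=C(C)C2=O)C=1C | intermediate
9 | cis-fused 4,4-dimethyl Δ1,Δ7-diene-3,9-dione 6-ketal | O=C1C=C[C@@]2(C)[C@H](C(OC)(OC)C=C(C)C2=O)C1(C)C | intermediate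
10 | cis-fused 4,4,8,10-tetramethyl Δ1,Δ7-diene-3,6,9-trione | O=C1C=C[C@@]2(C)[C@H](C(=O)C=C(C)C2=O)C1(C)C | intermediate
11 | potassium C5–C6 dienolate of 10 | [K+].O=C1C=C[C@@]2(C)C(=C([O-])C=C(C)C2=O)C1(C)C | intermediate
12 | C6 dienol triflate (Δ1,Δ5,Δ7-triene-3,9-dione) | O=C1C=C[C@@]2(C)C(=C(OS(=O)(=O)C(F)(F)F)C=C(C)C2=O)C1(C)C | intermediate
13 | 4,4,8,10β-tetramethyldecal-1,5,7-triene-3,9-dione | O=C1C=C[C@@]2(C)C(=CC=C(C)C2=O)C1(C)C | intermediate
14 | trans-fused 3,9-dione, C8 epimers | O=C1CC[C@@]2(C)[C@@H](CCC(C)C2=O)C1(C)C | intermediate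
15 | trans-fused 3,9-dione, 8α-methyl | O=C1CC[C@@]2(C)[C@@H](CC[C@@H](C)C2=O)C1(C)C | intermediate
16 | 3β-hydroxy-9-ketone | O[C@H]1CC[C@@]2(C)[C@@H](CC[C@@H](C)C2=O)C1(C)C | intermediate
17 | drim-9(11)-en-3β-ol | O[C@H]1CC[C@@]2(C)[C@@H](CC[C@@H](C)C2=C)C1(C)C | intermediate
18 | 9α,11-epoxydriman-3β-ol | O[C@H]1CC[C@@]2(C)[C@@H](CC[C@@H](C)[C@]2(O3)C3)C1(C)C | intermediate
19 | furan-3-ylmethanol | OCc1ccoc1 | starting material
20 | 3-(chloromethyl)furan | ClCc1ccoc1 | intermediate
21 | furan-3-ylmethylmagnesium chloride | Cl[Mg]Cc1ccoc1 | intermediate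
22 | 15,16-epoxylabda-13(16),14-diene-3β,9α-diol | O[C@H]1CC[C@@]2(C)[C@@H](CC[C@@H](C)[C@]2(O)CCc2ccoc2)C1(C)C | intermediate
23 | furan endoperoxide of 22 (facial isomers) | O[C@H]1CC[C@@]2(C)[C@@H](CC[C@@H](C)[C@]2(O)CCC2=CC3OOC2O3)C1(C)C | intermediate
24 | 3β,9α,16-trihydroxylabd-13-en-15,16-olide (C16 epimers) | O[C@H]1CC[C@@]2(C)[C@@H](CC[C@@H](C)[C@]2(O)CCC2=CC(=O)OC2O)C1(C)C | intermediate
25 | sodium (Z)-3β,9α,16-trihydroxylabd-13-en-15-oate | [Na+].O[C@H]1CC[C@@]2(C)[C@@H](CC[C@@H](C)[C@]2(O)CC/C(CO)=C/C(=O)[O-])C1(C)C | intermediate
26 | 3β,9α-dihydroxylabd-13-en-15,16-olide | O[C@H]1CC[C@@]2(C)[C@@H](CC[C@@H](C)[C@]2(O)CCC2=CC(=O)OC2)C1(C)C | intermediate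
27 | 3β-acetoxy-9α-hydroxylabd-13-en-15,16-olide | CC(=O)O[C@H]1CC[C@@]2(C)[C@@H](CC[C@@H](C)[C@]2(O)CCC2=CC(=O)OC2)C1(C)C | target

**Step count**
Total step count: 18. Longest linear sequence: 16 (steps 1, 3–13 and 15–18).

**Steps most likely to fail**

1. **Step 3.**
   - What may go wrong: The cycloaddition may be too slow at a trisubstituted alkene wedged between the methyl-bearing C10 and the ketal carbon. The Lewis acid may ionize the ketal or strip the silyl group from the diene. The catalyst may also discriminate poorly between the enantiotopic alkene/face pairs, because the dienone offers no second binding point.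
   - Fallback principle: stereocontrol by a covalently bound auxiliary and activation by pressure. It sets out from 3 and comes back at 10.
   - Auxiliary: Acid-catalysed ketal exchange of 3 with threo-hydrobenzoin (enantiomer chosen to favour F2) gives the C2-symmetric spiroketal trans-7,9-dimethyl-2,3-diphenyl-1,4-dioxaspiro[4.5]deca-6,9-dien-8-one F1. Its two alkenes are homotopic and only the two faces differ, now as diastereotopic faces.
   - Cycloaddition: Uncatalysed cycloaddition with 5 under high pressure (about 13 kbar, CH2Cl2, rt) needs no Lewis acid. The diastereomeric adducts are separated by chromatography or crystallization to give the 10β-methyl hydrobenzoin-ketal adduct F2.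
   - Return to the route: Saegusa–Ito oxidation gives the hydrobenzoin-ketal dienedione F3. LDA/MeI gives the 4,4-dimethyl hydrobenzoin ketal F4. Aqueous trifluoroacetic acid then gives 10.

2. **Step 7.**
   - What may go wrong: Under irreversible conditions the base may take a γ-hydrogen of the exposed C8 methyl instead of the hindered C5–H. The cross-conjugated triflate that results leaves C5 in the cis configuration.
   - Fallback principle: reversible enolization, for which γ-deprotonation is harmless, and removal of C6 through the unhindered C7 methylene. It sets out from 10 and comes back at 14.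
   - Epimerization: DBU in toluene equilibrates C5. The trans-fused enedione F5 is separated and the cis isomer is resubmitted.
   - Deoxygenation: Zn in AcOH reduces only the enedione C7=C8 bond to give the trans-fused Δ1-ene-3,6,9-trione F6. KHMDS and the pyridyl triflimide at −78 °C deprotonate C7 to give the Δ6-enol triflate F7. Pd/formate reduction gives the Δ1,Δ6-diene-3,9-dione F8.
   - Return to the route: H2 (1 atm) over Pd/C saturates both disubstituted alkenes to give 14.

3. **Step 15.**
   - What may go wrong: Magnesium halide may rearrange the epoxide to the C9 aldehyde before substitution occurs. The SN2 approach to C11 runs parallel to the axial C10 methyl and may be slow. The furylmethyl reagent may also react through furan C2.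
   - Fallback principle: the C11–C12 bond is made by olefination at an sp2 carbon. It sets out from 17 and comes back at 22.
   - Aldehyde: OsO4 (cat.)/NMO dihydroxylates 17 from the α face to give drimane-3β,9α,11-triol F9. TEMPO (cat.)/NCS oxidizes only the primary alcohol to give 3β,9α-dihydroxydriman-11-al F10.
   - Olefination: 20 and PPh3 give (furan-3-ylmethyl)triphenylphosphonium chloride F11. A Wittig reaction of F10 with F11 and NaHMDS gives the 11-ene 15,16-epoxylabda-11,13(16),14-triene-3β,9α-diol F12.
   - Return to the route: Diimide (TsNHNH2, NaOAc) reduces the disubstituted alkene without touching the furan and gives 22.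

**Further compounds**
F1 | step 3 | trans-7,9-dimethyl-2,3-diphenyl-1,4-dioxaspiro[4.5]deca-6,9-dien-8-one (one enantiomer; hydrobenzoin stereocenters left unspecified in the SMILES of F1–F4) | CC1=CC2(C=C(C)C1=O)OC(c1ccccc1)C(c1ccccc1)O2
F2 | step 3 | 10β-methyl hydrobenzoin-ketal adduct | CC(C)(C)[Si](C)(C)OC1=CC[C@@]2(C)[C@H](C3(OC(c4ccccc4)C(c4ccccc4)O3)C=C(C)C2=O)[C@@H]1C
F3 | step 3 | hydrobenzoin-ketal dienedione | O=C1C=C[C@@]2(C)[C@H](C3(OC(c4ccccc4)C(c4ccccc4)O3)C=C(C)C2=O)[C@@H]1C
F4 | step 3 | 4,4-dimethyl hydrobenzoin ketal | O=C1C=C[C@@]2(C)[C@H](C3(OC(c4ccccc4)C(c4ccccc4)O3)C=C(C)C2=O)C1(C)C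
F5 | step 7 | trans-fused enedione | O=C1C=C[C@@]2(C)[C@@H](C(=O)C=C(C)C2=O)C1(C)C
F6 | step 7 | trans-fused Δ1-ene-3,6,9-trione (C8 epimers) | O=C1C=C[C@@]2(C)[C@@H](C(=O)CC(C)C2=O)C1(C)C
F7 | step 7 | Δ6-enol triflate | O=C1C=C[C@@]2(C)[C@@H](C(OS(=O)(=O)C(F)(F)F)=CC(C)C2=O)C1(C)C
F8 | step 7 | Δ1,Δ6-diene-3,9-dione | O=C1C=C[C@@]2(C)[C@@H](C=CC(C)C2=O)C1(C)C
F9 | step 15 | drimane-3β,9α,11-triol | O[C@H]1CC[C@@]2(C)[C@@H](CC[C@@H](C)[C@]2(O)CO)C1(C)C
F10 | step 15 | 3β,9α-dihydroxydriman-11-al | O[C@H]1CC[C@@]2(C)[C@@H](CC[C@@H](C)[C@]2(O)C=O)C1(C)C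
F11 | step 15 | (furan-3-ylmethyl)triphenylphosphonium chloride | C(c1ccoc1)[P+](c1ccccc1)(c1ccccc1)c1ccccc1.[Cl-]
F12 | step 15 | 15,16-epoxylabda-11,13(16),14-triene-3β,9α-diol (E/Z) | O[C@H]1CC[C@@]2(C)[C@@H](CC[C@@H](C)[C@]2(O)C=Cc2ccoc2)C1(C)C
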